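Retrosynthesis (C1 = lactone carbonyl to C8 = pyran CH–CH3): cut the O7 ester to (E)-4-oxooct-2-enoic acid, the lactone O5–C1 bond, the pyran O–C8 bond with C5–C8 unmasked as a furan, and the C4–C5 bond between a malate-derived α-benzyloxy methyl ketone and 2,4-dimethylfuran.
Forward order: C1–C4 chain from diisopropyl (S)-malate, furyl addition at C4, pyran ring by oxidative furan ring expansion, δ-lactone by closure of C5–OH onto the C1 ester, side chain attached at O7 last, then removal of the O3 benzyl group.
Enabling feature: in the pyran ring O–C8(CH3)–C7(O)–C6(CH3)–C5(O)–C4(CH3) the oxygens sit on C5 and C7 and the methyls on C6 and C8, so C5–C8 is a masked 3,5-dimethylfuran; ring expansion through the C4 tertiary hydroxyl delivers the C5 ketone, the C6-methyl enone and the C8 methyl hemiketal at once.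
Stereochemistry: C3 from (S)-malate, C2 by anti Fráter–Seebach methylation, C4 by chelation-controlled furyl addition; C8, C7, C6 and C5 are relayed from C4 under substrate control; the E alkene comes from the aldol condensation.

Key step: step 6

Assumption: 2,4-dimethylfuran is taken as a purchasable starting material, and the C1–C8 numbering of the target is used for all intermediates, open-chain ones included.

Step 1
Reactants: 1 diisopropyl (S)-malate
Product: 3 diisopropyl (2S,3R)-2-hydroxy-3-methylbutanedioate, via dilithium alkoxide-enolate 2 (not isolated)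
Conditions: LiN(iPr)2 (2.2 equiv), THF, −78 to −20 °C; MeI, −78 to 0 °C
Reagents that add atoms: iodomethane, CI
Why: Fráter–Seebach alkylation, in which the chelated dilithium alkoxide-enolate 2 is methylated on the face away from the alkoxide-bearing side, should give mainly the anti (2S,3R) diester and so set the methyl-bearing centre that becomes C2.

Step 2
Reactants: 3 diisopropyl (2S,3R)-2-hydroxy-3-methylbutanedioate
Product: 4 isopropyl (2R,3S)-3-hydroxy-4-[methoxy(methyl)amino]-2-methyl-4-oxobutanoate
Conditions: MeNH(OMe)·HCl, iPrMgCl, THF, −20 to 0 °C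
Reagents that add atoms: N,O-dimethylhydroxylamine hydrochloride, CNOC.Cl
Why: Hydroxyl-directed Weinreb amidation with Me(MeO)NMgCl, in which the magnesium alkoxide of the free hydroxyl chelates and activates the neighbouring α-hydroxy ester while the other ester is α-branched and unactivated, should confine aminolysis to the ester carbon that becomes C4.

Step 3
Reactants: 4 isopropyl (2R,3S)-3-hydroxy-4-[methoxy(methyl)amino]-2-methyl-4-oxobutanoate
Product: 5 isopropyl (2R,3S)-3-(benzyloxy)-4-[methoxy(methyl)amino]-2-methyl-4-oxobutanoate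
Conditions: BnOC(=NH)CCl3, TfOH (cat.), CH2Cl2/cyclohexane, 0 °C to rt
Reagents that add atoms: benzyl 2,2,2-trichloroacetimidate, N=C(OCc1ccccc1)C(Cl)(Cl)Cl
Why: Acid-catalysed O-benzylation with a trichloroacetimidate needs no alkoxide, which avoids the β-elimination toward the ester and the epimerisation of the α-methyl centre that Williamson conditions would risk.

Step 4
Reactants: 5 isopropyl (2R,3S)-3-(benzyloxy)-4-[methoxy(methyl)amino]-2-methyl-4-oxobutanoate
Product: 6 isopropyl (2R,3S)-3-(benzyloxy)-2-methyl-4-oxopentanoate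
Conditions: MeMgBr, THF, −40 to 0 °C
Reagents that add atoms: methylmagnesium bromide, C[Mg]Br
Why: Weinreb ketone synthesis, in which the N-methoxy-N-methylamide takes up one methyl group and releases the ketone only on quench, should leave the α-branched isopropyl ester untouched at this temperature.

Step 5
Reactants: 6 isopropyl (2R,3S)-3-(benzyloxy)-2-methyl-4-oxopentanoate; 7 2,4-dimethylfuran
Product: 10 isopropyl (2R,3S,4R)-3-(benzyloxy)-4-(3,5-dimethylfuran-2-yl)-4-hydroxy-2-methylpentanoate, via (3,5-dimethylfuran-2-yl)lithium 8 (not isolated), via (3,5-dimethylfuran-2-yl)magnesium bromide 9 (not isolated)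
Conditions: 7, n-BuLi, THF, 0 °C; MgBr2·OEt2, −78 to 0 °C; 6, THF, −78 °C; NH4Cl (aq), −78 °C
Reagents that add atoms: none
Why: Cram-chelate-controlled Grignard addition to an α-alkoxy ketone, with magnesium bridging the ketone and benzyloxy oxygens so that the furyl group enters on the carbonyl face opposite the C2 branch, should set C4 as (4R), and the cold quench keeps the tertiary alkoxide from closing onto the hindered isopropyl ester.

Step 6
Reactants: 10 isopropyl (2R,3S,4R)-3-(benzyloxy)-4-(3,5-dimethylfuran-2-yl)-4-hydroxy-2-methylpentanoate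
Product: 12 isopropyl (2R,3S)-3-(benzyloxy)-3-[(2R)-6-hydroxy-2,4,6-trimethyl-3-oxo-3,6-dihydro-2H-pyran-2-yl]-2-methylpropanoate (both C8 anomers), via Z-enedione 11 (not isolated)
Conditions: NBS, NaHCO3, NaOAc, THF/H2O (4:1), 0 °C
Reagents that add atoms: water, O
Why: This is the Achmatowicz oxidative ring expansion of a tertiary 2-furyl carbinol: bromonium-initiated addition of water across the 2,5-positions of the trialkylfuran followed by loss of HBr opens the furan to Z-enedione 11, with carbonyls at C5 and C8. The C4 hydroxyl, the only free one, then adds to the C8 ketone in a 6-exo-trig closure, forming the pyran through the C4–O–C8 bond and leaving the C5 ketone, the C6-methyl enone and the C8 methyl hemiketal in place. The closest known reaction type is the NBS- or peracid-mediated rearrangement of 2-furyl carbinols, tertiary carbinols and 5-methylfurans included, to 6-hydroxy-2H-pyran-3(6H)-ones. The only new stereocentre, the C8 hemiketal carbon, forms as an anomer mixture under thermodynamic control and needs no control because step 7 makes it planar again, while the quaternary C4 cannot epimerise. The step needs chemoselective oxidation of the furan and closure to the six-membered hemiketal: the trisubstituted furan is by far the most electron-rich π-system, the buffer protects the ester and benzyl ether, and the benzyl group on O3 rules out a competing bicyclic ketal.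

Step 7
Reactants: 12 isopropyl (2R,3S)-3-(benzyloxy)-3-[(2R)-6-hydroxy-2,4,6-trimethyl-3-oxo-3,6-dihydro-2H-pyran-2-yl]-2-methylpropanoate
Product: 14 isopropyl (2R,3S)-3-(benzyloxy)-2-methyl-3-[(2R,6S)-2,4,6-trimethyl-3-oxo-3,6-dihydro-2H-pyran-2-yl]propanoate, via C8 oxocarbenium ion 13 (not isolated)
Conditions: Et3SiH, CF3CO2H, CH2Cl2, −40 to 0 °C
Reagents that add atoms: none
Why: Ionic hydrogenation of the hemiketal (Kishi reduction): acid ionises 12 to the conjugated oxocarbenium ion 13, and Et3SiH should deliver hydride to C8 on the ring face of the C4 methyl, away from the branched C1–C3 chain, so that the C8 methyl ends cis to that chain as in the target.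

Step 8
Reactants: 14 isopropyl (2R,3S)-3-(benzyloxy)-2-methyl-3-[(2R,6S)-2,4,6-trimethyl-3-oxo-3,6-dihydro-2H-pyran-2-yl]propanoate
Product: 15 isopropyl (2R,3S)-3-(benzyloxy)-2-methyl-3-[(2R,4R,5R,6S)-2,4,6-trimethyl-3-oxo-5-(4,4,5,5-tetramethyl-1,3,2-dioxaborolan-2-yl)tetrahydro-2H-pyran-2-yl]propanoate
Conditions: B2pin2, CuCl (cat.), DPEphos (cat.), NaOtBu (cat.), MeOH (2 equiv), THF, rt
Reagents that add atoms: bis(pinacolato)diboron, CC1(C)OB(OC1(C)C)B1OC(C)(C)C(C)(C)O1
Why: Copper-catalysed conjugate borylation of the cyclic enone should place boron on C7 from the ring face opposite the adjacent C8 methyl and the C4 chain, and alkoxide-mediated equilibration of the ketone α-centre should leave the C6 methyl equatorial because the axial epimer is syn-diaxial to the C4 methyl.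

Step 9
Reactants: 15 isopropyl (2R,3S)-3-(benzyloxy)-2-methyl-3-[(2R,4R,5R,6S)-2,4,6-trimethyl-3-oxo-5-(4,4,5,5-tetramethyl-1,3,2-dioxaborolan-2-yl)tetrahydro-2H-pyran-2-yl]propanoate
Product: 16 isopropyl (2R,3S)-3-(benzyloxy)-3-[(2R,4R,5R,6S)-5-hydroxy-2,4,6-trimethyl-3-oxotetrahydro-2H-pyran-2-yl]-2-methylpropanoate
Conditions: NaBO3·4H2O, THF/H2O (1:1), 0 °C to rt
Reagents that add atoms: sodium perborate (NaBO3, used as the tetrahydrate), [Na+].[O-]OB=O
Why: Perborate oxidation of the pinacol boronate (carbon migrates from boron to oxygen with retention) turns C7–B into C7–OH at near-neutral pH, which should spare the β-hydroxy ketone from dehydration and the ester from hydrolysis.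

Step 10
Reactants: 16 isopropyl (2R,3S)-3-(benzyloxy)-3-[(2R,4R,5R,6S)-5-hydroxy-2,4,6-trimethyl-3-oxotetrahydro-2H-pyran-2-yl]-2-methylpropanoate
Product: 17 isopropyl (2R,3S)-3-(benzyloxy)-3-[(2S,3S,4R,5R,6S)-3,5-dihydroxy-2,4,6-trimethyltetrahydro-2H-pyran-2-yl]-2-methylpropanoate
Conditions: NaBH4, MeOH, −40 °C
Reagents that add atoms: none
Why: Borohydride reduction by axial attack on the ring ketone, on the face opposite the axial C4 methyl, should give the equatorial C5 alcohol, syn to the C7 hydroxyl.

Step 11
Reactants: 17 isopropyl (2R,3S)-3-(benzyloxy)-3-[(2S,3S,4R,5R,6S)-3,5-dihydroxy-2,4,6-trimethyltetrahydro-2H-pyran-2-yl]-2-methylpropanoate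
Product: 18 3-O-benzyl-7-O-deacylbotcinin I, the trans-fused pyrano-δ-lactone (2R,3S,4R,5S,6R,7R,8S) with free equatorial C7–OH and benzyl ether on O3
Conditions: CSA (cat.), toluene, 60 °C
Reagents that add atoms: none
Why: Acid-catalysed lactonisation (intramolecular transesterification) of the δ-hydroxy isopropyl ester should close only the six-membered ring from C5–OH to C1, the diequatorial C5–O and C4–C3 bonds giving the trans fusion, while acid leaves the axial C2 methyl unepimerised.

Step 12
Reactants: 19 hexan-2-one; 20 glyoxylic acid (as the monohydrate)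
Product: 21 (E)-4-oxooct-2-enoic acid
Conditions: pyrrolidine, AcOH, MeOH, 60 °C
Reagents that add atoms: none
Why: Amine-mediated crossed aldol condensation of a methyl ketone with glyoxylic acid should proceed through the less substituted enamine at the methyl group, and dehydration under equilibrating conditions should give the E enone acid.

Step 13
Reactants: 18 3-O-benzyl-7-O-deacylbotcinin I; 21 (E)-4-oxooct-2-enoic acid
Product: 23 3-O-benzylbotcinin I, via Yamaguchi mixed anhydride 22 (not isolated)
Conditions: 2,4,6-Cl3C6H2COCl, Et3N, toluene, 0 °C to rt; then 18, DMAP, rt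
Reagents that add atoms: none
Why: Yamaguchi esterification, in which DMAP attacks mixed anhydride 22 at the unhindered enoyl carbonyl and passes the acyl group to the single free hydroxyl (C7) of 18, is mild enough not to epimerise C2 or isomerise the E alkene.

Step 14
Reactants: 23 3-O-benzylbotcinin I
Product: 24 botcinin I
Conditions: BCl3, C6HMe5, CH2Cl2, −78 °C; MeOH quench
Reagents that add atoms: none
Why: Lewis-acid debenzylation with BCl3 and pentamethylbenzene as benzyl-cation scavenger (Friedel–Crafts capture) is non-reductive, so the enone alkene, ketone, ester and lactone should survive at −78 °C.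

Compound list
1 | diisopropyl (S)-malate | CC(C)OC(=O)C[C@H](O)C(=O)OC(C)C | starting material
2 | dilithium alkoxide-enolate of 1 | CC(C)OC(O[Li])=C[C@H](O[Li])C(=O)OC(C)C | intermediate
3 | diisopropyl (2S,3R)-2-hydroxy-3-methylbutanedioate | CC(C)OC(=O)[C@H](C)[C@H](O)C(=O)OC(C)C | intermediate
4 | isopropyl (2R,3S)-3-hydroxy-4-[methoxy(methyl)amino]-2-methyl-4-oxobutanoate | CC(C)OC(=O)[C@H](C)[C@H](O)C(=O)N(C)OC | intermediate
5 | isopropyl (2R,3S)-3-(benzyloxy)-4-[methoxy(methyl)amino]-2-methyl-4-oxobutanoate | CC(C)OC(=O)[C@H](C)[C@H](OCc1ccccc1)C(=O)N(C)OC | intermediate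
6 | isopropyl (2R,3S)-3-(benzyloxy)-2-methyl-4-oxopentanoate | CC(C)OC(=O)[C@H](C)[C@H](OCc1ccccc1)C(C)=O | intermediate
7 | 2,4-dimethylfuran | Cc1cc(C)co1 | starting material
8 | (3,5-dimethylfuran-2-yl)lithium | [Li]c1oc(C)cc1C | intermediate
9 | (3,5-dimethylfuran-2-yl)magnesium bromide | Cc1cc(C)c([Mg]Br)o1 | intermediate
10 | isopropyl (2R,3S,4R)-3-(benzyloxy)-4-(3,5-dimethylfuran-2-yl)-4-hydroxy-2-methylpentanoate | CC(C)OC(=O)[C@H](C)[C@H](OCc1ccccc1)[C@@](c1oc(C)cc1C)(C)O | intermediate
11 | isopropyl (2R,3S,4R,6Z)-3-(benzyloxy)-4-hydroxy-2,4,6-trimethyl-5,8-dioxonon-6-enoate | CC(C)OC(=O)[C@H](C)[C@H](OCc1ccccc1)[C@@](C)(O)C(=O)/C(C)=C\C(C)=O | intermediate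
12 | isopropyl (2R,3S)-3-(benzyloxy)-3-[(2R)-6-hydroxy-2,4,6-trimethyl-3-oxo-3,6-dihydro-2H-pyran-2-yl]-2-methylpropanoate (C8 anomers) | CC(C)OC(=O)[C@H](C)[C@H](OCc1ccccc1)[C@@]1(C)OC(C)(O)C=C(C)C1=O | intermediate
13 | C8 oxocarbenium ion of 12 (2,4,6-trimethyl-3-oxo-2H-pyran-1-ium carrying the C1–C3 chain at C4) | CC(C)OC(=O)[C@H](C)[C@H](OCc1ccccc1)[C@@]1(C)[O+]=C(C)C=C(C)C1=O | intermediate
14 | isopropyl (2R,3S)-3-(benzyloxy)-2-methyl-3-[(2R,6S)-2,4,6-trimethyl-3-oxo-3,6-dihydro-2H-pyran-2-yl]propanoate | CC(C)OC(=O)[C@H](C)[C@H](OCc1ccccc1)[C@@]1(C)O[C@@H](C)C=C(C)C1=O | intermediate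
15 | isopropyl (2R,3S)-3-(benzyloxy)-2-methyl-3-[(2R,4R,5R,6S)-2,4,6-trimethyl-3-oxo-5-(4,4,5,5-tetramethyl-1,3,2-dioxaborolan-2-yl)tetrahydro-2H-pyran-2-yl]propanoate | CC(C)OC(=O)[C@H](C)[C@H](OCc1ccccc1)[C@@]1(C)O[C@@H](C)[C@H](B2OC(C)(C)C(C)(C)O2)[C@@H](C)C1=O | intermediate
16 | isopropyl (2R,3S)-3-(benzyloxy)-3-[(2R,4R,5R,6S)-5-hydroxy-2,4,6-trimethyl-3-oxotetrahydro-2H-pyran-2-yl]-2-methylpropanoate | CC(C)OC(=O)[C@H](C)[C@H](OCc1ccccc1)[C@@]1(C)O[C@@H](C)[C@H](O)[C@@H](C)C1=O | intermediate
17 | isopropyl (2R,3S)-3-(benzyloxy)-3-[(2S,3S,4R,5R,6S)-3,5-dihydroxy-2,4,6-trimethyltetrahydro-2H-pyran-2-yl]-2-methylpropanoate | CC(C)OC(=O)[C@H](C)[C@H](OCc1ccccc1)[C@@]1(C)O[C@@H](C)[C@H](O)[C@@H](C)[C@@H]1O | intermediate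
18 | 3-O-benzyl-7-O-deacylbotcinin I (trans-fused pyrano-δ-lactone, C7–OH free) | O[C@@H]1[C@@H](C)[C@@H]2OC(=O)[C@H](C)[C@H](OCc3ccccc3)[C@@]2(C)O[C@H]1C | intermediate
19 | hexan-2-one | CCCCC(C)=O | starting material
20 | glyoxylic acid (used as the monohydrate) | O=CC(=O)O | starting material
21 | (E)-4-oxooct-2-enoic acid | CCCCC(=O)/C=C/C(=O)O | intermediate
22 | (E)-4-oxooct-2-enoic 2,4,6-trichlorobenzoic anhydride | CCCCC(=O)/C=C/C(=O)OC(=O)c1c(Cl)cc(Cl)cc1Cl | intermediate
23 | 3-O-benzylbotcinin I | CCCCC(=O)/C=C/C(=O)O[C@@H]1[C@@H](C)[C@@H]2OC(=O)[C@H](C)[C@H](OCc3ccccc3)[C@@]2(C)O[C@H]1C | intermediate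
24 | botcinin I | CCCCC(=O)/C=C/C(=O)O[C@@H]1[C@@H](C)[C@@H]2OC(=O)[C@H](C)[C@H](O)[C@@]2(C)O[C@H]1C | target

Total step count: 14. Longest linear sequence: 13 steps (steps 1–11, 13 and 14, from 1 to 24); the side-chain acid 21 is one step (step 12) from 19 and 20.

Steps most likely to fail

Step 5. The ortho-substituted furyl nucleophile is hindered and may deprotonate the methyl ketone instead of adding. Chelation may also be incomplete, eroding facial selectivity at C4, and the tertiary alkoxide may close onto the isopropyl ester before the quench. The fallback sets out from Weinreb amide 5 and rejoins the route at carbinol 10, with the roles of the two carbon groups at C4 exchanged. Amide 5 is acylated with (3,5-dimethylfuran-2-yl)lithium 8 (THF, −78 °C) to give the furyl ketone isopropyl (2R,3S)-3-(benzyloxy)-4-(3,5-dimethylfuran-2-yl)-2-methyl-4-oxobutanoate F1, which has no enolisable methyl group. The methyl group is then added with the non-chelating reagent MeTi(OiPr)3 (Et2O, −20 °C to rt). Under Felkin–Anh control, with the benzyloxy group antiperiplanar to the incoming methyl, this should lead to the same (4R) configuration that chelation control gives with the furyl nucleophile, and so to 10.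

Step 7. The oxocarbenium ion is nearly flat, so hydride may be delivered to the face of the C1–C3 chain instead of the face of the C4 methyl, or to both faces; internal hydride transfer from the benzylic CH2 would have the same wrong facial sense. The fallback sets out from ketone 6 and returns at enone 14, and it exchanges the roles of hydrogen and methyl at C8 so that attack on the chain face becomes the productive one. Br/Mg exchange of 2-bromo-3-methylfuran with iPrMgCl·LiCl gives (3-methylfuran-2-yl)magnesium chloride F2. This adds to 6 under the chelation control of step 5 to give isopropyl (2R,3S,4R)-3-(benzyloxy)-4-hydroxy-2-methyl-4-(3-methylfuran-2-yl)pentanoate F3. The same NBS ring expansion gives the hemiacetal isopropyl (2R,3S)-3-(benzyloxy)-3-[(2R)-6-hydroxy-2,4-dimethyl-3-oxo-3,6-dihydro-2H-pyran-2-yl]-2-methylpropanoate F4, in which C8 is CH–OH. Acetylation (Ac2O, pyridine, DMAP) gives isopropyl (2R,3S)-3-[(2R)-6-acetoxy-2,4-dimethyl-3-oxo-3,6-dihydro-2H-pyran-2-yl]-3-(benzyloxy)-2-methylpropanoate F5. AlMe3 (CH2Cl2, −78 °C) then ionises the acetate and transfers methyl to C8. A carbon nucleophile responds more strongly than hydride to the same facial bias, and attack on the chain face now places the C8 methyl cis to the chain, as in 14.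

Step 8. Borylcupration of the α-methyl enone may be sluggish, equilibration at C6 may be incomplete, and the β-oxygenated ketone may eliminate back to the enone during oxidation. The fallback sets out from enone 14 and returns at hydroxy ketone 16. Weitz–Scheffer epoxidation (tBuOOH, DBU, CH2Cl2, 0 °C) should deliver the peroxide to C7 trans to the C8 methyl and give the 6,7-epoxy ketone of 14 (epoxide oxygen trans to the C8 methyl and the C1–C3 chain) F6. SmI2 (THF/MeOH, −78 °C) then cleaves the C6–O bond α to the ketone; the C7 hydroxyl stays in place, and protonation at C6 with equilibration to the equatorial methyl gives 16.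

Further compounds
F1 | step 5 | isopropyl (2R,3S)-3-(benzyloxy)-4-(3,5-dimethylfuran-2-yl)-2-methyl-4-oxobutanoate | CC(C)OC(=O)[C@H](C)[C@H](OCc1ccccc1)C(=O)c1oc(C)cc1C
F2 | step 7 | (3-methylfuran-2-yl)magnesium chloride | Cc1ccoc1[Mg]Cl
F3 | step 7 | isopropyl (2R,3S,4R)-3-(benzyloxy)-4-hydroxy-2-methyl-4-(3-methylfuran-2-yl)pentanoate | CC(C)OC(=O)[C@H](C)[C@H](OCc1ccccc1)[C@@](c1occc1C)(C)O
F4 | step 7 | isopropyl (2R,3S)-3-(benzyloxy)-3-[(2R)-6-hydroxy-2,4-dimethyl-3-oxo-3,6-dihydro-2H-pyran-2-yl]-2-methylpropanoate | CC(C)OC(=O)[C@H](C)[C@H](OCc1ccccc1)[C@@]1(C)OC(O)C=C(C)C1=O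
F5 | step 7 | isopropyl (2R,3S)-3-[(2R)-6-acetoxy-2,4-dimethyl-3-oxo-3,6-dihydro-2H-pyran-2-yl]-3-(benzyloxy)-2-methylpropanoate | CC(C)OC(=O)[C@H](C)[C@H](OCc1ccccc1)[C@@]1(C)OC(OC(C)=O)C=C(C)C1=O
F6 | step 8 | 6,7-epoxy ketone of 14 (epoxide oxygen trans to the C8 methyl) | CC(C)OC(=O)[C@H](C)[C@H](OCc1ccccc1)[C@@]1(C)O[C@@H](C)[C@@H]2O[C@]2(C)C1=O
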